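**Retrosynthetic overview**
1. Daucane numbering: C1 = quaternary ring-fusion carbon (CH3), C2/C3 = CH2, C4 = C(OH)(i-Pr), C5 = ring-fusion CH, C6 = CH–O-aroyl, C7 = CH2, C8 = C(CH3)=, C9 = =CH, C10 = CH–O-tigloyl. Ring A = cyclopentane C1–C5, ring B = cycloheptene C1/C5–C10. β = the face of the C1 methyl group and H5 (cis-fused bicycle); O4, O6 and O10 are all α.
2. Endgame: both esters go on last. The 10α-carbinol comes from a dauc-8-en-10-one, C8=C9 from Saegusa–Ito oxidation of the saturated 10-ketone, and the 6α-carbinol from chelation-controlled reduction of a 4-hydroxy-6,10-dione.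
3. Key disconnection: C1–C5 and C8–C9 are cut together. The forward step is an intramolecular (4+3) cycloaddition of a 2-ethoxyallyl cation (C9–C10–C1) with a 2-silyloxydiene (C5=C6–C7=C8), joined by the tether C2–C3–C4. Rings A and B form in the same operation, and no ring of the target exists before it.
4. Enabling feature: in ring B, O10 sits on the central carbon of the three-carbon arc C9–C10–C1 and O6 on an inner carbon of the four-carbon arc C5–C8. This 1,5-dioxygenation is the pattern of an oxyallyl cation plus an enone-derived diene. The C4 carbinol of ring A is β to C6, so O4 and O6 can be tied into a temporary Si(i-Pr)2 ring that fixes diene geometry and face.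
5. Precursor: ozonolysis of (S)-terpinen-4-ol supplies ten of the fifteen skeletal carbons and the C4 stereocentre (C1 as methyl ketone, C6 as aldehyde). C7–C8–CH3 comes from (E)-1-bromopropene and C10–C9 from ethyl vinyl ether.

Key step: step 6

Assumption: (S)-(+)-terpinen-4-ol is taken in enantiopure form. Material of lower enantiomeric purity would have to be enriched first, because C4 is the only source of absolute configuration.

**Step 1**
Reactants: 1 (S)-(+)-terpinen-4-ol
Product: 2 (3S)-3-hydroxy-6-oxo-3-(propan-2-yl)heptanal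
Conditions: O3, CH2Cl2, −78 °C; then Me2S, −78 °C to rt
Reagents that add atoms: ozone, [O-][O+]=O
Why: Ozonolysis (Criegee mechanism) with reductive work-up cleaves the only C=C bond, unmasking C6 as aldehyde and C1 as methyl ketone, and the C4 carbinol centre passes through these neutral conditions unchanged.

**Step 2**
Reactants: 2 (3S)-3-hydroxy-6-oxo-3-(propan-2-yl)heptanal; 3 (E)-1-bromoprop-1-ene
Product: 4 (5S,8E)-5,7-dihydroxy-5-(propan-2-yl)dec-8-en-2-one (both C7 epimers)
Conditions: CrCl2 (4 equiv), NiCl2 (2 mol %), DMF, rt; then H2O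
Reagents that add atoms: none
Why: In the Nozaki–Hiyama–Kishi reaction the alkenylchromium species keeps the E geometry, adds to the aldehyde much faster than to the ketone and tolerates the free hydroxyl, and the new carbinol centre needs no control because step 3 oxidises it.

**Step 3**
Reactants: 4 (5S,8E)-5,7-dihydroxy-5-(propan-2-yl)dec-8-en-2-one
Product: 5 (2E,6S)-6-hydroxy-6-(propan-2-yl)dec-2-ene-4,9-dione
Conditions: IBX, DMSO, rt
Reagents that add atoms: none
Why: IBX oxidation converts the secondary allylic alcohol into the E-enone under neutral conditions, while the tertiary alcohol cannot be oxidised and C4 is untouched.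

**Step 4**
Reactants: 5 (2E,6S)-6-hydroxy-6-(propan-2-yl)dec-2-ene-4,9-dione
Product: 7 4-{(4R)-2,2,4-tri(propan-2-yl)-6-[(E)-prop-1-enyl]-4H-1,3,2-dioxasilin-4-yl}butan-2-one, via silyl monotriflate 6 (not isolated)
Conditions: i-Pr2Si(OTf)2, 2,6-lutidine, CH2Cl2, −78 to 0 °C; then Et3N, 0 °C to rt
Reagents that add atoms: diisopropylsilyl bis(trifluoromethanesulfonate), CC(C)[Si](OS(=O)(=O)C(F)(F)F)(OS(=O)(=O)C(F)(F)F)C(C)C
Why: O-silylation of the tertiary alcohol is followed by intramolecular soft enolisation and O-silylation (silyl triflate plus Et3N) of the one ketone that closes a six-membered ring, so that α′-deprotonation at C5 gives the cross-conjugated 2-silyloxydiene and the ring locks C5=C6 with C4 trans to C7.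

**Step 5**
Reactants: 7 4-{(4R)-2,2,4-tri(propan-2-yl)-6-[(E)-prop-1-enyl]-4H-1,3,2-dioxasilin-4-yl}butan-2-one; 8 ethyl vinyl ether
Product: 10 2-ethoxy-3-methyl-5-{(4R)-2,2,4-tri(propan-2-yl)-6-[(E)-prop-1-enyl]-4H-1,3,2-dioxasilin-4-yl}pent-1-en-3-ol (both carbinol epimers), via 1-ethoxyvinyllithium 9 (not isolated)
Conditions: 8, t-BuLi, THF, −78 to 0 °C; then 7, −78 °C; then H2O
Reagents that add atoms: none
Why: The acyl-anion equivalent 1-ethoxyvinyllithium adds 1,2 to the methyl ketone while the hindered silyl dienol ether is inert at −78 °C, and the new C1 carbinol centre forms without control because it is lost on ionisation in step 6.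

**Step 6**
Reactants: 10 2-ethoxy-3-methyl-5-{(4R)-2,2,4-tri(propan-2-yl)-6-[(E)-prop-1-enyl]-4H-1,3,2-dioxasilin-4-yl}pent-1-en-3-ol
Product: 13 4α,6-(diisopropylsilanediyldioxy)-5βH-dauc-6-en-10-one (1β-CH3; 4β-i-Pr; 8β-H), via 2-ethoxyallyl cation 11 (not isolated), via O-ethyl oxocarbenium ion 12 (not isolated)
Conditions: Tf2O (1.1 equiv), 2,6-lutidine (3 equiv), CH2Cl2 (dilute), −78 °C; then H2O
Reagents that add atoms: water, O
Why: Proposed new method: O-triflation and ionisation of the tertiary 2-ethoxyallylic alcohol gives cation 11, whose tertiary terminus C1 is attacked by the nucleophilic carbon C5 of the cyclic silyl dienol ether while the enol-ether terminus C9 closes on C8, a concerted but asynchronous [4π+2π] (4+3) cycloaddition to oxocarbenium ion 12, which water converts into ketone 13. The closest known reaction type is the intramolecular (4+3) cycloaddition of 2-alkoxyallyl cations, generated in the same way from 2-alkoxyallylic alcohols with Tf2O and 2,6-lutidine, with butadienes or furans on a three-atom tether; what is new is the 2-silyloxydiene as four-carbon partner, a much better nucleophile whose polarity matches the cation (C5 δ− to C1 δ+, C9 δ− to C8 δ+). Ring A closes in a 5-exo mode (C5 onto C1, C10 outside the ring) and ring B in a 7-endo mode (C9 onto C8), each π system reacting on one face only. C5 is controlled by C4: in the nearly planar dioxasilinene the tether and the isopropyl group stand on opposite faces, the cation can reach only the tether face, and so H5 ends cis to isopropyl and C6 cis to O4. C1 is controlled by the compact (endo) arrangement, in which the methyl group that must occupy the inner position of the cation points away from the diene and from the silylene ring, whereas in the extended arrangement it would lie under C6 and O6, so methyl and H5 become cis, and the E-propenyl group places H8 on the same face, a centre that is erased in step 11. The step needs (4+3) rather than (3+2) closure and capture faster than proton loss: closure of C9 on C6 would be a geometrically disfavoured 5-(enolendo)-exo-trig process, the ethyl group blocks closure through oxygen, the ring keeps C4 outside so that the s-cis diene is accessible, and the high nucleophilicity of the silyl enol ether should outrun elimination.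

**Step 7**
Reactants: 13 4α,6-(diisopropylsilanediyldioxy)-5βH-dauc-6-en-10-one
Product: 14 4α-hydroxy-5βH-daucane-6,10-dione (1β-CH3; 8β-H)
Conditions: HF·pyridine, pyridine, THF, 0 °C
Reagents that add atoms: none
Why: Fluoride cleaves both Si–O bonds and the liberated enol is protonated at C7, and the buffered, weakly acidic medium is chosen to avoid retro-aldol cleavage, dehydration at C4 and epimerisation at C5.

**Step 8**
Reactants: 14 4α-hydroxy-5βH-daucane-6,10-dione
Product: 16 4α,6α-dihydroxy-5βH-daucan-10-one, via diethylborinate chelate 15 (not isolated)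
Conditions: Et2BOMe, THF/MeOH 4:1, −78 °C; NaBH4, −78 °C; then MeOH co-evaporation
Reagents that add atoms: none
Why: In the Narasaka–Prasad reduction, boron chelation between O4 and the C6 carbonyl activates this ketone over the C10 ketone, and external hydride should enter from the β face, which carries only H5, because the α face is closed by C1 and C3, so O6 becomes α (6R).

**Step 9**
Reactants: 17 4-hydroxybenzoic acid
Product: 19 4-(tert-butyldimethylsilyloxy)benzoic acid, via bis-silyl derivative 18 (not isolated)
Conditions: TBSCl (2.2 equiv), imidazole, DMF, rt; then AcOH/THF/H2O, rt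
Reagents that add atoms: tert-butyldimethylsilyl chloride, CC(C)(C)[Si](C)(C)Cl
Why: Standard bis-silylation is followed by selective hydrolysis of the silyl ester, which is far more labile than the aryl silyl ether.

**Step 10**
Reactants: 16 4α,6α-dihydroxy-5βH-daucan-10-one; 19 4-(tert-butyldimethylsilyloxy)benzoic acid
Product: 20 6α-[4-(tert-butyldimethylsilyloxy)benzoyloxy]-4α-hydroxy-5βH-daucan-10-one
Conditions: DCC, DMAP (cat.), CH2Cl2, rt
Reagents that add atoms: none
Why: Steglich esterification acylates the secondary C6 hydroxyl while the tertiary C4 hydroxyl is too hindered, and C6 keeps its configuration because its C–O bond is not broken.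

**Step 11**
Reactants: 20 6α-[4-(tert-butyldimethylsilyloxy)benzoyloxy]-4α-hydroxy-5βH-daucan-10-one
Product: 22 6α-[4-(tert-butyldimethylsilyloxy)benzoyloxy]-4α-trimethylsilyloxy-5βH-dauc-8-en-10-one, via bis-TMS enol ether 21 (not isolated)
Conditions: TMSOTf, Et3N, CH2Cl2, 0 °C; then Pd(OAc)2 (1.1 equiv), MeCN, rt
Reagents that add atoms: trimethylsilyl trifluoromethanesulfonate, C[Si](C)(C)OS(=O)(=O)C(F)(F)F
Why: In the Saegusa–Ito oxidation the C10 ketone can enolise only towards C9 because C1 is quaternary, TMSOTf also caps the C4 hydroxyl, and syn β-hydride elimination of H8 from the palladium enolate places the double bond at C8=C9 and erases the C8 centre.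

**Step 12**
Reactants: 22 6α-[4-(tert-butyldimethylsilyloxy)benzoyloxy]-4α-trimethylsilyloxy-5βH-dauc-8-en-10-one
Product: 23 6α-[4-(tert-butyldimethylsilyloxy)benzoyloxy]-4α-trimethylsilyloxy-5βH-dauc-8-en-10α-ol
Conditions: NaBH4, CeCl3·7H2O, MeOH, −78 °C
Reagents that add atoms: none
Why: Luche reduction is 1,2-selective, and in the favoured ring B conformer (C4 and the C6 ester equatorial, C2 axial on the α face, C1 methyl near the carbonyl plane) hydride should attack C10 from the convex β face, anti to C2, giving the 10α-alcohol (10S).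

**Step 13**
Reactants: 23 6α-[4-(tert-butyldimethylsilyloxy)benzoyloxy]-4α-trimethylsilyloxy-5βH-dauc-8-en-10α-ol; 24 tigloyl chloride
Product: 25 6α-[4-(tert-butyldimethylsilyloxy)benzoyloxy]-10α-tigloyloxy-4α-trimethylsilyloxy-5βH-dauc-8-ene
Conditions: Et3N, DMAP (cat.), CH2Cl2, 0 °C to rt
Reagents that add atoms: none
Why: DMAP-catalysed acylation with the acid chloride leaves the C10–O bond intact, so C10 is retained, and the E-configured tigloyl group is configurationally stable under these conditions.

**Step 14**
Reactants: 25 6α-[4-(tert-butyldimethylsilyloxy)benzoyloxy]-10α-tigloyloxy-4α-trimethylsilyloxy-5βH-dauc-8-ene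
Product: 26 target, (1R,4R,5S,6R,10S)-4-hydroxy-6-(4-hydroxybenzoyloxy)-10-[(E)-2-methylbut-2-enoyloxy]dauc-8-ene
Conditions: TBAF, AcOH, THF, 0 °C
Reagents that add atoms: none
Why: Buffered fluoride desilylation removes the phenolic TBS ether and the tertiary TMS ether without touching either ester, the allylic system or any stereocentre.

**Compound list**
1 | (S)-(+)-terpinen-4-ol | CC1=CC[C@](O)(C(C)C)CC1 | starting material
2 | (3S)-3-hydroxy-6-oxo-3-(propan-2-yl)heptanal | CC(=O)CC[C@@](CC=O)(O)C(C)C | intermediate
3 | (E)-1-bromoprop-1-ene | C/C=C/Br | starting material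
4 | (5S,8E)-5,7-dihydroxy-5-(propan-2-yl)dec-8-en-2-one, both C7 epimers | CC(=O)CC[C@@](CC(O)/C=C/C)(O)C(C)C | intermediate
5 | (2E,6S)-6-hydroxy-6-(propan-2-yl)dec-2-ene-4,9-dione | CC(=O)CC[C@@](CC(=O)/C=C/C)(O)C(C)C | intermediate
6 | O-[diisopropyl(trifluoromethanesulfonyloxy)silyl] ether of 5 | CC(=O)CC[C@@](CC(=O)/C=C/C)(O[Si](C(C)C)(C(C)C)OS(=O)(=O)C(F)(F)F)C(C)C | intermediate
7 | 4-{(4R)-2,2,4-tri(propan-2-yl)-6-[(E)-prop-1-enyl]-4H-1,3,2-dioxasilin-4-yl}butan-2-one | CC(=O)CC[C@]1(C=C(/C=C/C)O[Si](C(C)C)(C(C)C)O1)C(C)C | intermediate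
8 | ethyl vinyl ether | C=COCC | starting material
9 | 1-ethoxyvinyllithium | [Li]C(=C)OCC | intermediate
10 | 2-ethoxy-3-methyl-5-{(4R)-2,2,4-tri(propan-2-yl)-6-[(E)-prop-1-enyl]-4H-1,3,2-dioxasilin-4-yl}pent-1-en-3-ol, both carbinol epimers | C=C(OCC)C(C)(O)CC[C@]1(C=C(/C=C/C)O[Si](C(C)C)(C(C)C)O1)C(C)C | intermediate
11 | 2-ethoxyallyl cation derived from 10 | C=C(OCC)[C+](C)CC[C@]1(C=C(/C=C/C)O[Si](C(C)C)(C(C)C)O1)C(C)C | intermediate
12 | O-ethyl oxocarbenium ion of 13 | CC[O+]=C1C[C@@H](C)C=C3[C@@H]2[C@@]1(C)CC[C@@]2(O[Si](C(C)C)(C(C)C)O3)C(C)C | intermediate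
13 | 4α,6-(diisopropylsilanediyldioxy)-5βH-dauc-6-en-10-one (1β-CH3, 4β-i-Pr, 8β-H) | O=C1C[C@@H](C)C=C3[C@@H]2[C@@]1(C)CC[C@@]2(O[Si](C(C)C)(C(C)C)O3)C(C)C | intermediate
14 | 4α-hydroxy-5βH-daucane-6,10-dione | O=C1C[C@@H](C)CC(=O)[C@@H]2[C@@]1(C)CC[C@@]2(O)C(C)C | intermediate
15 | 4-O-diethylboryl derivative (chelate) of 14 | O=C1C[C@@H](C)CC(=O)[C@@H]2[C@@]1(C)CC[C@@]2(OB(CC)CC)C(C)C | intermediate
16 | 4α,6α-dihydroxy-5βH-daucan-10-one | O=C1C[C@@H](C)C[C@@H](O)[C@@H]2[C@@]1(C)CC[C@@]2(O)C(C)C | intermediate
17 | 4-hydroxybenzoic acid | OC(=O)c1ccc(O)cc1 | starting material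
18 | tert-butyldimethylsilyl 4-(tert-butyldimethylsilyloxy)benzoate | CC(C)(C)[Si](C)(C)OC(=O)c1ccc(O[Si](C)(C)C(C)(C)C)cc1 | intermediate
19 | 4-(tert-butyldimethylsilyloxy)benzoic acid | OC(=O)c1ccc(O[Si](C)(C)C(C)(C)C)cc1 | intermediate
20 | 6α-[4-(tert-butyldimethylsilyloxy)benzoyloxy]-4α-hydroxy-5βH-daucan-10-one | O=C1C[C@@H](C)C[C@@H](OC(=O)c3ccc(O[Si](C)(C)C(C)(C)C)cc3)[C@@H]2[C@@]1(C)CC[C@@]2(O)C(C)C | intermediate
21 | 10-trimethylsilyl enol ether (C9=C10) and 4-O-TMS ether of 20 | C[Si](C)(C)OC1=C[C@@H](C)C[C@@H](OC(=O)c3ccc(O[Si](C)(C)C(C)(C)C)cc3)[C@@H]2[C@@]1(C)CC[C@@]2(O[Si](C)(C)C)C(C)C | intermediate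
22 | 6α-[4-(tert-butyldimethylsilyloxy)benzoyloxy]-4α-trimethylsilyloxy-5βH-dauc-8-en-10-one | O=C1C=C(C)C[C@@H](OC(=O)c3ccc(O[Si](C)(C)C(C)(C)C)cc3)[C@@H]2[C@@]1(C)CC[C@@]2(O[Si](C)(C)C)C(C)C | intermediate
23 | 6α-[4-(tert-butyldimethylsilyloxy)benzoyloxy]-4α-trimethylsilyloxy-5βH-dauc-8-en-10α-ol | O[C@H]1C=C(C)C[C@@H](OC(=O)c3ccc(O[Si](C)(C)C(C)(C)C)cc3)[C@@H]2[C@@]1(C)CC[C@@]2(O[Si](C)(C)C)C(C)C | intermediate
24 | tigloyl chloride, (E)-2-methylbut-2-enoyl chloride | C/C=C(\C)C(=O)Cl | starting material
25 | 6α-[4-(tert-butyldimethylsilyloxy)benzoyloxy]-10α-tigloyloxy-4α-trimethylsilyloxy-5βH-dauc-8-ene | C/C=C(\C)C(=O)O[C@H]1C=C(C)C[C@@H](OC(=O)c3ccc(O[Si](C)(C)C(C)(C)C)cc3)[C@@H]2[C@@]1(C)CC[C@@]2(O[Si](C)(C)C)C(C)C | intermediate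
26 | CNP0273650.13, (1R,4R,5S,6R,10S)-4-hydroxy-6-(4-hydroxybenzoyloxy)-10-[(E)-2-methylbut-2-enoyloxy]dauc-8-ene | C/C=C(\C)C(=O)O[C@H]1C=C(C)C[C@@H](OC(=O)c2ccc(O)cc2)[C@@H]2[C@@]1(C)CC[C@@]2(O)C(C)C | target

Total step count: 14. Longest linear sequence: 13 steps (steps 1–8 and 10–14, from 1).

**Steps most likely to fail**

1. Step 6.
- What may go wrong: the cation loses a proton to give a 2-ethoxydiene before it is captured; the reaction stops after the first C–C bond with loss of silicon; or closure runs through the extended arrangement and erodes the cis ring fusion.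
- Fallback: it sets out from 10 and comes back at 14, making the two bonds one after the other by known reactions.
- Ring A: ionisation of 10 with ZnBr2 in CH2Cl2 at −78 to 0 °C is used only for the Lewis-acid-mediated α-tert-alkylation of the silyl enol ether (C5 onto C1). Treating the crude product with aqueous HF in MeCN hydrolyses the ethyl enol ether and removes silicon. This gives (E)-1-[(1R,2R,5R)-2-acetyl-5-hydroxy-2-methyl-5-(propan-2-yl)cyclopentyl]but-2-en-1-one F1, in which acetyl, butenoyl and hydroxyl are all cis.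
- Ring B: the kinetic lithium enolate of the methyl ketone of F1 (LiHMDS, THF, −78 to 0 °C) closes the ring by intramolecular Michael addition to the propenyl ketone and gives 14. The C8 centre is erased in step 11, so its configuration is of no consequence.

2. Step 4.
- What may go wrong: silylation of the hindered tertiary carbinol by the bulky bis-triflate is sluggish; enolisation goes to the wrong site (the methyl ketone, or γ-deprotonation of the enone); or the activated C4 oxygen is lost by β-elimination.
- Fallback: it sets out from 5 and comes back at 7, building the silicon bridge from a small monofunctional silane.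
- Sequence: i-Pr2SiHCl, imidazole and DMAP in DMF give (2E,6S)-6-(diisopropylsilyloxy)-6-(propan-2-yl)dec-2-ene-4,9-dione F2. NBS in CH2Cl2 at 0 °C converts its Si–H bond into the bromosilane (2E,6S)-6-[bromo(diisopropyl)silyloxy]-6-(propan-2-yl)dec-2-ene-4,9-dione F3. Et3N then closes the ring by intramolecular O-silylation of the C6 enol to give 7.

3. Step 8.
- What may go wrong: the two hindered ketones are not discriminated well enough; hydride is delivered from the α face; or C5 epimerises or the ring opens by retro-aldol cleavage while the β-hydroxy ketone 14 is handled.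
- Fallback: it sets out from 13 and comes back at 16, setting C6 by hydrogenation instead of hydride reduction so that 14 is never made.
- Sequence: H2 over Rh/Al2O3 in EtOAc should add to the β face of the C6=C7 silyl enol ether of 13, since the α face is covered by C1 and C9. This gives 4α,6α-(diisopropylsilanediyldioxy)-5βH-daucan-10-one F4, and HF·pyridine in THF then frees diol 16.

**Further compounds**
F1 | step 6 | (E)-1-[(1R,2R,5R)-2-acetyl-5-hydroxy-2-methyl-5-(propan-2-yl)cyclopentyl]but-2-en-1-one | CC(=O)[C@]1(C)CC[C@@](O)(C(C)C)[C@@H]1C(=O)/C=C/C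
F2 | step 4 | (2E,6S)-6-(diisopropylsilyloxy)-6-(propan-2-yl)dec-2-ene-4,9-dione | CC(=O)CC[C@@](CC(=O)/C=C/C)(O[SiH](C(C)C)C(C)C)C(C)C
F3 | step 4 | (2E,6S)-6-[bromo(diisopropyl)silyloxy]-6-(propan-2-yl)dec-2-ene-4,9-dione | CC(=O)CC[C@@](CC(=O)/C=C/C)(O[Si](Br)(C(C)C)C(C)C)C(C)C
F4 | step 8 | 4α,6α-(diisopropylsilanediyldioxy)-5βH-daucan-10-one | O=C1C[C@@H](C)C[C@@H]3[C@@H]2[C@@]1(C)CC[C@@]2(O[Si](C(C)C)(C(C)C)O3)C(C)C
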